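**Plan**

- Retrosynthetic cuts, in order: the ester C–O bond; the ring bond O1–C2 of the oxolane (benzylic carbon to oxygen); then, in one operation, the C2–C3 bond (aldol) and the bond from C4 to its benzylic carbon (conjugate addition of an aryl acyl-anion equivalent).
- Enabling feature: in the oxolane (O1, C2 aryl, C3 acyloxymethyl, C4 arylmethyl, C5), the carbons C5, C4, C3 and the exocyclic acyloxymethyl carbon are the four-carbon chain of a 5-alkoxybutenolide. Its β-carbon (C4) and α-carbon (C3) each carry exactly one aryl-bearing carbon.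
- Forward: butenolide, lithiated aryl dithiane and O-benzylvanillin are joined in one flask (no ring forms). LiAlH4 then opens the lactone acetal to a triol, and the oxolane, the only ring made, closes by capture of the benzylic cation. Esterification, desulfurisation and debenzylation follow.
- Stereochemistry: C4 comes from attack anti to the (5S)-menthyloxy group, which derives from (+)-menthol. C3 is set by relay from C4 (trans in the lactone, which is 3,4-cis in the oxolane). C2 is set in the reversible ring closure (2,3-trans). The side-chain centre comes from (R)-2-methylbutanoic acid.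

Key step: step 4

Abbreviations in names: Ar = 4-(benzyloxy)-3-methoxyphenyl; Men = (1S,2R,5S)-2-isopropyl-5-methylcyclohexyl, the alkyl group of (+)-menthol.

Assumption: the aldol carbinol centre of the key-step product is expected as a mixture of epimers. The (R) epimer is drawn and both are carried on together, because this centre is ionised and re-set in the ring closure. 4-(Benzyloxy)-3-methoxybenzaldehyde is taken as a commercial compound.

**Route**

Step 1
Reactants: 1 furfural
Product: 3 5-hydroxyfuran-2(5H)-one (racemic at the hemiacetal carbon), via furfural 2,5-endoperoxide 2 (not isolated)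
Conditions: O2, hν (visible), methylene blue (C16H18ClN3S, cat.), MeOH, rt
Reagents that add atoms: dioxygen, O=O
Why: Dye-sensitised singlet-oxygen [4+2] cycloaddition to the furan gives endoperoxide 2, which methanol cleaves with loss of the formyl carbon as methyl formate, the standard photo-oxygenation of furfural to the hydroxybutenolide.

Step 2
Reactants: 3 5-hydroxyfuran-2(5H)-one; 4 (+)-menthol, (1S,2R,5S)-2-isopropyl-5-methylcyclohexan-1-ol
Product: 6 (5S)-5-(Men-oxy)furan-2(5H)-one, via the 5R acetal epimer 5 (not isolated)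
Conditions: p-TsOH·H2O (cat.), toluene, reflux (Dean–Stark); crystallisation from petroleum ether, −20 °C; mother liquor re-equilibrated with p-TsOH·H2O (cat.) and recrystallised
Reagents that add atoms: none
Why: Acid-catalysed acetalisation of the pseudo-acid gives both C5 epimers, which interconvert under the acid, so that crystallisation should draw the less soluble (5S) epimer out of the equilibrium (crystallisation-induced diastereomer transformation, the mirror image of the familiar (−)-menthol case).

Step 3
Reactants: 7 4-(benzyloxy)-3-methoxybenzaldehyde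
Product: 8 2-Ar-1,3-dithiane, 2-[4-(benzyloxy)-3-methoxyphenyl]-1,3-dithiane
Conditions: HS(CH2)3SH, BF3·OEt2 (0.2 equiv), CH2Cl2, 0 °C → rt
Reagents that add atoms: propane-1,3-dithiol, SCCCS
Why: Lewis-acid-catalysed thioacetalisation of an aromatic aldehyde turns the formyl carbon into a latent acyl anion, and the benzyl and methyl ethers are inert at this catalyst loading.

Step 4
Reactants: 8 2-Ar-1,3-dithiane; 6 (5S)-5-(Men-oxy)furan-2(5H)-one; 7 4-(benzyloxy)-3-methoxybenzaldehyde
Product: 12 (3R,4S,5S)-3-[(R)-Ar(hydroxy)methyl]-4-(2-Ar-1,3-dithian-2-yl)-5-(Men-oxy)dihydrofuran-2(3H)-one, via 2-lithio dithiane 9 (not isolated), via lithium enolate 10 (not isolated), via lithium aldolate 11 (not isolated)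
Conditions: n-BuLi, THF, −78 → −30 °C; 6, −78 °C; 7, −78 °C; aq NH4Cl, −78 °C
Reagents that add atoms: none
Why: Deprotonation of 8 gives the sulfur-stabilised carbanion 9, which adds 1,4 to butenolide 6 to give lithium enolate 10, and this adds to the carbonyl of 7 to give aldolate 11, protonated cold to 12; the closest known reaction type is the tandem conjugate addition–aldol of lithiated 2-aryl-1,3-dithianes with 5-alkoxyfuran-2(5H)-ones. No ring closes, so no mode of ring closure applies; two skeletal bonds form, lactone C4 to the dithiane carbon and lactone C3 to the carbinol carbon. The new centre at lactone C4 is controlled by the (5S) acetal carbon, whose menthyloxy group blocks one face so that the bulky carbanion enters anti to it (4,5-trans). The new centre at lactone C3 is controlled by the dithianyl group just placed on C4, which sends the aldehyde to the opposite face of the enolate (3,4-trans). The carbinol centre is only loosely governed by the Zimmerman–Traxler geometry of the cyclic lithium enolate and need not be selective, since it is ionised in step 6. The step needs 1,4- over 1,2-addition and two facial selectivities: the soft, hindered aryl dithianyl anion and the exposed β-carbon secure the first, the rigid five-membered ring with its acetal substituent secures the others, and adding 7 only after 6 is consumed keeps 9 away from the aldehyde.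

Step 5
Reactants: 12 key-step adduct
Product: 13 (2S,3S)-2-[(R)-Ar(hydroxy)methyl]-3-(2-Ar-1,3-dithian-2-yl)butane-1,4-diol
Conditions: LiAlH4, THF, 0 °C → rt; Fieser work-up (H2O, aq NaOH)
Reagents that add atoms: none
Why: LiAlH4 reduction of the γ-alkoxy lactone takes the carbonyl to CH2OH and frees the acetal carbon as an aldehyde that is reduced in turn with expulsion of menthol, which should outpace retro-aldol at 0 °C and leaves the former C3 and C4 centres untouched.

Step 6
Reactants: 13 triol
Product: 14 [(2R,3S,4S)-2-Ar-4-(2-Ar-1,3-dithian-2-yl)oxolan-3-yl]methanol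
Conditions: camphor-10-sulfonic acid (0.1 equiv), CH2Cl2, 0 °C → rt; Et3N quench
Reagents that add atoms: none
Why: Acid ionises the electron-rich benzylic alcohol (SN1 cyclodehydration of a 1-aryl-1,4-diol) and the hydroxymethyl on the dithianyl-bearing carbon closes the five-membered ring (the other hydroxymethyl could only give an oxetane), so that under these reversible conditions both carbinol epimers should converge on the 2,3-trans oxolane, which sets C2 as R.

Step 7
Reactants: 14 oxolane alcohol; 15 (R)-2-methylbutanoic acid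
Product: 17 [(2R,3S,4S)-2-Ar-4-(2-Ar-1,3-dithian-2-yl)oxolan-3-yl]methyl (2R)-2-methylbutanoate, via O-acylisourea 16 (not isolated)
Conditions: DCC, 4-(dimethylamino)pyridine (cat.), CH2Cl2, 0 °C → rt
Reagents that add atoms: none
Why: Steglich esterification through O-acylisourea 16 acylates the only free hydroxyl of 14, and the α-centre of this simple aliphatic acid should not epimerise under these near-neutral conditions at 0 °C.

Step 8
Reactants: 17 dithiane ester
Product: 18 [(2R,3S,4S)-2-Ar-4-(Ar-methyl)oxolan-3-yl]methyl (2R)-2-methylbutanoate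
Conditions: Raney Ni (W-2), EtOH–THF, rt → 50 °C
Reagents that add atoms: none
Why: Raney nickel hydrogenolysis of both C–S bonds (Mozingo-type desulfurisation) turns the dithiane carbon into the benzylic CH2 faster than the ring C2–O bond or the ester can react, and any partial loss of benzyl groups is harmless because they are removed next.

Step 9
Reactants: 18 dibenzyl ether
Product: 19 [(2R,3S,4S)-2-(4-hydroxy-3-methoxyphenyl)-4-(4-hydroxy-3-methoxybenzyl)oxolan-3-yl]methyl (2R)-2-methylbutanoate
Conditions: H2 (1 atm), 10% Pd/C, EtOAc, rt, stopped when both benzyl groups are gone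
Reagents that add atoms: none
Why: Palladium-catalysed hydrogenolysis cleaves the two aryl benzyl ethers, which in a neutral aprotic solvent should react faster than the benzylic alkyl ether bond C2–O of the ring, and the ester and all four stereocentres are untouched.

**Compound list**

1 | furfural | O=Cc1ccco1 | starting material
2 | furfural 2,5-endoperoxide (2,3,7-trioxabicyclo[2.2.1]hept-5-ene-1-carbaldehyde), formed in the flask | O=CC12C=CC(OO1)O2 | intermediate
3 | 5-hydroxyfuran-2(5H)-one (racemic) | O=C1C=CC(O)O1 | intermediate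
4 | (+)-menthol, (1S,2R,5S)-2-isopropyl-5-methylcyclohexan-1-ol | CC(C)[C@H]1CC[C@H](C)C[C@@H]1O | starting material
5 | (5R)-5-{[(1S,2R,5S)-2-isopropyl-5-methylcyclohexyl]oxy}furan-2(5H)-one, equilibrating epimer | O=C1O[C@@H](O[C@H]2C[C@@H](C)CC[C@@H]2C(C)C)C=C1 | intermediate
6 | (5S)-5-{[(1S,2R,5S)-2-isopropyl-5-methylcyclohexyl]oxy}furan-2(5H)-one | O=C1O[C@H](O[C@H]2C[C@@H](C)CC[C@@H]2C(C)C)C=C1 | intermediate
7 | 4-(benzyloxy)-3-methoxybenzaldehyde | COc1cc(C=O)ccc1OCc1ccccc1 | starting material
8 | 2-[4-(benzyloxy)-3-methoxyphenyl]-1,3-dithiane | COc1cc(C2SCCCS2)ccc1OCc1ccccc1 | intermediate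
9 | 2-lithio-2-[4-(benzyloxy)-3-methoxyphenyl]-1,3-dithiane, formed in the flask | [Li]C1(SCCCS1)c1ccc(OCc2ccccc2)c(OC)c1 | intermediate
10 | lithium (4S,5S)-4-{2-[4-(benzyloxy)-3-methoxyphenyl]-1,3-dithian-2-yl}-5-(menthyloxy)-4,5-dihydrofuran-2-olate, formed in the flask | [Li]OC1=C[C@H](C2(SCCCS2)c3ccc(OCc4ccccc4)c(OC)c3)[C@@H](O[C@H]5C[C@@H](C)CC[C@@H]5C(C)C)O1 | intermediate
11 | lithium alkoxide of 12 (aldolate), formed in the flask | [Li]O[C@@H](c1ccc(OCc2ccccc2)c(OC)c1)[C@@H]1C(=O)O[C@H](O[C@H]2C[C@@H](C)CC[C@@H]2C(C)C)[C@H]1C1(SCCCS1)c1ccc(OCc2ccccc2)c(OC)c1 | intermediate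
12 | (3R,4S,5S)-3-{(R)-[4-(benzyloxy)-3-methoxyphenyl](hydroxy)methyl}-4-{2-[4-(benzyloxy)-3-methoxyphenyl]-1,3-dithian-2-yl}-5-{[(1S,2R,5S)-2-isopropyl-5-methylcyclohexyl]oxy}dihydrofuran-2(3H)-one (3,4-trans, 4,5-trans; carbinol epimer drawn) | O[C@@H](c1ccc(OCc2ccccc2)c(OC)c1)[C@@H]1C(=O)O[C@H](O[C@H]2C[C@@H](C)CC[C@@H]2C(C)C)[C@H]1C1(SCCCS1)c1ccc(OCc2ccccc2)c(OC)c1 | intermediate
13 | (2S,3S)-2-{(R)-[4-(benzyloxy)-3-methoxyphenyl](hydroxy)methyl}-3-{2-[4-(benzyloxy)-3-methoxyphenyl]-1,3-dithian-2-yl}butane-1,4-diol | O[C@@H](c1ccc(OCc2ccccc2)c(OC)c1)[C@H](CO)[C@@H](CO)C1(SCCCS1)c1ccc(OCc2ccccc2)c(OC)c1 | intermediate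
14 | [(2R,3S,4S)-2-[4-(benzyloxy)-3-methoxyphenyl]-4-{2-[4-(benzyloxy)-3-methoxyphenyl]-1,3-dithian-2-yl}oxolan-3-yl]methanol | OC[C@@H]1[C@H](C2(SCCCS2)c3ccc(OCc4ccccc4)c(OC)c3)CO[C@H]1c5ccc(OCc6ccccc6)c(OC)c5 | intermediate
15 | (R)-2-methylbutanoic acid | CC[C@@H](C)C(=O)O | starting material
16 | N,N'-dicyclohexyl-O-[(2R)-2-methylbutanoyl]isourea, formed in the flask | CC[C@@H](C)C(=O)OC(=NC1CCCCC1)NC1CCCCC1 | intermediate
17 | [(2R,3S,4S)-2-[4-(benzyloxy)-3-methoxyphenyl]-4-{2-[4-(benzyloxy)-3-methoxyphenyl]-1,3-dithian-2-yl}oxolan-3-yl]methyl (2R)-2-methylbutanoate | CC[C@@H](C)C(=O)OC[C@@H]1[C@H](C2(SCCCS2)c3ccc(OCc4ccccc4)c(OC)c3)CO[C@H]1c5ccc(OCc6ccccc6)c(OC)c5 | intermediate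
18 | [(2R,3S,4S)-2-[4-(benzyloxy)-3-methoxyphenyl]-4-[4-(benzyloxy)-3-methoxybenzyl]oxolan-3-yl]methyl (2R)-2-methylbutanoate | CC[C@@H](C)C(=O)OC[C@@H]1[C@H](Cc2ccc(OCc3ccccc3)c(OC)c2)CO[C@H]1c4ccc(OCc5ccccc5)c(OC)c4 | intermediate
19 | [(2R,3S,4S)-2-(4-hydroxy-3-methoxyphenyl)-4-(4-hydroxy-3-methoxybenzyl)oxolan-3-yl]methyl (2R)-2-methylbutanoate | CC[C@@H](C)C(=O)OC[C@@H]1[C@H](Cc2ccc(O)c(OC)c2)CO[C@H]1c1ccc(O)c(OC)c1 | target

**Step count**

Total: 9 steps. Longest linear sequence: 8 steps (furfural 1 to target 19 through steps 1, 2, 4, 5, 6, 7, 8 and 9).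

**Steps most likely to fail**

Step 4. The one-flask sequence may lose control through 1,2-addition or proton transfer by the carbanion, through attack of left-over carbanion on the aldehyde, or through retro-aldol of the aldolate before the quench. The fallback separates the two bond formations. It sets out from 6 and 8: after the conjugate addition, the enolate is protonated with aq NH4Cl and the Michael adduct (4S,5S)-4-{2-[4-(benzyloxy)-3-methoxyphenyl]-1,3-dithian-2-yl}-5-(menthyloxy)dihydrofuran-2(3H)-one F1 is isolated and purified. Its enolate 10 is then regenerated with LiN(iPr)2 in THF at −78 °C, free of any dithianyl anion, aldehyde 7 is added, and a cold quench brings the route back at 12.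

Step 6. The benzylic cation may be diverted by Friedel–Crafts closure of the dithiane-bearing arene (held close by the quaternary dithiane carbon) to an aryltetralin, by sulfur participation, or by incomplete equilibration to the 2,3-trans ring. The fallback removes sulfur before the cation is made. It sets out from 13: Raney Ni in EtOH–THF at rt should give the sulfur-free triol (2S,3S)-2-{(R)-[4-(benzyloxy)-3-methoxyphenyl](hydroxy)methyl}-3-[4-(benzyloxy)-3-methoxybenzyl]butane-1,4-diol F2. Camphor-10-sulfonic acid in CH2Cl2 then closes F2, in the long-established cyclodehydration of a sulfur-free 1-aryl-1,4-diol, to [(2R,3S,4S)-2-[4-(benzyloxy)-3-methoxyphenyl]-4-[4-(benzyloxy)-3-methoxybenzyl]oxolan-3-yl]methanol F3. Esterification of F3 with 15 (DCC, 4-(dimethylamino)pyridine, CH2Cl2) comes back to the route at 18.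

Step 8. Over-reduction on the nickel surface may open the ring by hydrogenolysis of the benzylic C2–O bond, or desulfurisation at the hindered quaternary carbon may stall. The fallback replaces surface hydrogenolysis by a radical chain. It sets out from 17: excess Bu3SnH with AIBN in refluxing toluene reduces the benzylic dithiane to CH2 by homolytic C–S cleavage, which leaves benzylic C–O bonds, the ester and the benzyl ethers alone. It comes back at 18 in one operation, and no new compound is made on this path (F0).

**Further compounds**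

F1 | step 4 | (4S,5S)-4-{2-[4-(benzyloxy)-3-methoxyphenyl]-1,3-dithian-2-yl}-5-{[(1S,2R,5S)-2-isopropyl-5-methylcyclohexyl]oxy}dihydrofuran-2(3H)-one | O=C1C[C@H](C2(SCCCS2)c3ccc(OCc4ccccc4)c(OC)c3)[C@@H](O[C@H]5C[C@@H](C)CC[C@@H]5C(C)C)O1
F2 | step 6 | (2S,3S)-2-{(R)-[4-(benzyloxy)-3-methoxyphenyl](hydroxy)methyl}-3-[4-(benzyloxy)-3-methoxybenzyl]butane-1,4-diol | O[C@@H](c1ccc(OCc2ccccc2)c(OC)c1)[C@H](CO)[C@@H](CO)Cc1ccc(OCc2ccccc2)c(OC)c1
F3 | step 6 | [(2R,3S,4S)-2-[4-(benzyloxy)-3-methoxyphenyl]-4-[4-(benzyloxy)-3-methoxybenzyl]oxolan-3-yl]methanol | OC[C@@H]1[C@H](Cc2ccc(OCc3ccccc3)c(OC)c2)CO[C@H]1c4ccc(OCc5ccccc5)c(OC)c4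
F0 | step 8 | none | none
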